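**Plan**

1. Numbering: isoflavan rings A/C (O1, C2, C3, C4, C7-OH), ring B (C1'–C6'), pyran ring D = O1''–C2''(CH3)2–C3''H=C4''H fused at C4'/C5'.
2. Retrosynthetic cuts, in order: 7-O-MOM; C3'–CH2 of the prenyl group (Claisen from O2'); C2''–C3'' and C4''–C5' together (ring D, two-carbon unit = acetylene); O2'-allyl; C4–OH and O2'-benzyl (hydrogenolysis); C4–H (ketone); C3–C1' (α-arylation).
3. Forward: the purchased chromanone (rings A/C) is arylated with a ring B bromide that already carries the O–C(CH3)2–CO2Et arm; C3 is then fixed; ring D is closed in step 9; the prenyl group moves from O2' to C3' in step 10.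
4. Feature that makes the event possible: C2'' is a tertiary carbon on the aryl ether oxygen O1'', so its carboxylic acid (lost as CO2 in the event) gives a stabilised α-aryloxy radical. C5', ortho to O1'' and para to O2' on the electron-rich ring B, is the only unshielded ortho CH.
5. Stereochemistry: the single stereocenter C3 (R) is set by asymmetric transfer hydrogenation of the racemic isoflavanone with dynamic kinetic resolution; the helper stereocenter at C4 is then removed by hydrogenolysis.

Key step: step 9

Assumption: the (R,R) catalyst is taken to give the 4R alcohol, as it does with 4-chromanone (the (S,S) catalyst would be used if the sense were opposite); carbonate 10 is taken as a purchased reagent.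

**Step 1**
Reactants: 1 4-bromobenzene-1,3-diol; 2 ethyl 2-bromo-2-methylpropanoate
Product: 3 ethyl 2-(4-bromo-3-hydroxyphenoxy)-2-methylpropanoate
Conditions: K2CO3 (2.5 equiv), DMF, 60 °C
Reagents that add atoms: none
Why: Williamson-type O-alkylation with a tertiary α-bromo ester, in which the phenoxide para to bromine is the more nucleophilic and far less hindered of the two, so the bulky electrophile should take O1 and leave the ortho-bromo OH free.

**Step 2**
Reactants: 3 ethyl 2-(4-bromo-3-hydroxyphenoxy)-2-methylpropanoate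
Product: 4 ethyl 2-[3-(benzyloxy)-4-bromophenoxy]-2-methylpropanoate
Conditions: BnBr, K2CO3, DMF, rt
Reagents that add atoms: benzyl bromide, BrCc1ccccc1
Why: Williamson benzylation of the remaining acidic ortho-bromophenol; benzyl is chosen because step 6 removes it together with the C4 oxygen.

**Step 3**
Reactants: 5 7-hydroxychroman-4-one
Product: 6 7-(methoxymethoxy)chroman-4-one
Conditions: MOMCl, i-Pr2NEt, CH2Cl2, 0 °C to rt
Reagents that add atoms: chloromethyl methyl ether, COCCl
Why: Standard MOM protection of the phenol, which must stay masked so that only the 2'-OH is allylated in step 7.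

**Step 4**
Reactants: 4 ethyl 2-[3-(benzyloxy)-4-bromophenoxy]-2-methylpropanoate; 6 7-(methoxymethoxy)chroman-4-one (1.5 equiv)
Product: 7 ethyl 2-{3-(benzyloxy)-4-[7-(methoxymethoxy)-4-oxochroman-3-yl]phenoxy}-2-methylpropanoate (racemic isoflavanone)
Conditions: Pd(OAc)2 (5 mol %), XPhos (10 mol %), K3PO4, toluene, 100 °C
Reagents that add atoms: none
Why: Palladium-catalysed α-arylation of a ketone enolate with a bulky biarylphosphine and a weak phosphate base (to spare the ester and limit ring opening of the chromanone) should join ring B to C3, the ortho substituent suppressing a second arylation.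

**Step 5**
Reactants: 7 racemic isoflavanone
Product: 8 ethyl 2-{3-(benzyloxy)-4-[(3R,4R)-4-hydroxy-7-(methoxymethoxy)chroman-3-yl]phenoxy}-2-methylpropanoate (cis)
Conditions: RuCl[(R,R)-TsDPEN](p-cymene) (2 mol %), HCO2H/Et3N (5:2), EtOAc, 40 °C
Reagents that add atoms: none
Why: Asymmetric transfer hydrogenation with dynamic kinetic resolution, in which C3 of the α-aryl ketone epimerises quickly through the enol while the (R,R) catalyst reduces C4=O of one enantiomer from the face opposite the aryl group, so the cis (3R,4R) alcohol should form and C3 is set under catalyst control.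

**Step 6**
Reactants: 8 cis-(3R,4R) isoflavan-4-ol
Product: 9 ethyl 2-{3-hydroxy-4-[(3R)-7-(methoxymethoxy)chroman-3-yl]phenoxy}-2-methylpropanoate
Conditions: H2 (3 bar), 10% Pd/C, EtOH/AcOH (20:1), rt
Reagents that add atoms: none
Why: Hydrogenolysis should cleave both benzylic C–O bonds (the 2'-O-benzyl ether and the C4–OH activated by the para 7-oxygen), which removes the temporary C4 stereocenter without touching C3.

**Step 7**
Reactants: 9 phenol from step 6; 10 tert-butyl 2-methylbut-3-en-2-yl carbonate
Product: 11 ethyl 2-{4-[(3R)-7-(methoxymethoxy)chroman-3-yl]-3-[(2-methylbut-3-en-2-yl)oxy]phenoxy}-2-methylpropanoate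
Conditions: Pd(PPh3)4 (5 mol %), THF, 0 °C to rt, short reaction time
Reagents that add atoms: none
Why: Palladium-catalysed decarboxylative allylic etherification (Tsuji–Trost type), in which the phenoxide attacks the more substituted end of the 1,1-dimethylallyl palladium complex under kinetic control to give the tertiary ether on the only free OH.

**Step 8**
Reactants: 11 ester from step 7
Product: 12 2-{4-[(3R)-7-(methoxymethoxy)chroman-3-yl]-3-[(2-methylbut-3-en-2-yl)oxy]phenoxy}-2-methylpropanoic acid
Conditions: LiOH·H2O, THF/MeOH/H2O, 40 °C; then 1 M HCl to pH 4 at 0 °C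
Reagents that add atoms: lithium hydroxide, [Li+].[OH-]
Why: Saponification of the hindered, non-enolisable ester; the MOM ether and the tertiary allyl ether are base-stable and should survive the brief cold acidification.

**Step 9**
Reactants: 12 acid from step 8; 13 acetylene
Product: 15 (3R)-3-{2,2-dimethyl-7-[(2-methylbut-3-en-2-yl)oxy]-2H-chromen-6-yl}-7-(methoxymethoxy)chroman, via N-acyloxyphthalimide ester 14 (not isolated)
Conditions: NHPI, DIC, DMAP (cat.), CH2Cl2, rt; evaporate; then fac-Ir(ppy)3 (1 mol %), HC≡CH (1 atm), MeCN, 450 nm LEDs, rt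
Reagents that add atoms: N-hydroxyphthalimide, O=C1c2ccccc2C(=O)N1O (its atoms stay in 14 only)
Why: Proposed new method: single-electron reduction of 14 by photoexcited fac-Ir(ppy)3 releases CO2 and phthalimide anion and leaves the tertiary α-aryloxy radical at C2'', which adds to acetylene (first bond, C2''–C3'') to give a σ-vinyl radical that attacks the ortho carbon C5' of ring B (second bond, C4''–C5'); the cyclohexadienyl radical is then oxidised by tetravalent iridium and deprotonated by phthalimide anion, so the process is redox-neutral. The closest known reaction type is the photoredox decarboxylative radical (4+2) annulation of N-acyloxyphthalimides of α-aryloxy acids with electron-poor alkenes to chromans, together with photoredox radical additions to acetylene gas; acetylene as the two-carbon partner giving the 2H-chromene directly has not been shown. Ring D closes in a six-membered mode by ortho attack of the rapidly inverting vinyl radical on the arene (homolytic aromatic substitution), which gives a cyclohexadienyl radical stabilised by both ring B oxygens, whereas five-membered ipso attack at C4' would not. No stereocenter is formed and C3 is not involved. The step needs site selectivity for C5' over C3': C3' lies between two tertiary-alkyl ether oxygens, and the bulky 2'-O-(1,1-dimethylallyl) group, turned away from the chromanyl group at C1', covers C3' and gears the reacting arm toward C5'.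

**Step 10**
Reactants: 15 chromene from step 9
Product: 16 6-[(3R)-7-(methoxymethoxy)chroman-3-yl]-2,2-dimethyl-8-(3-methylbut-2-en-1-yl)-2H-chromen-7-ol
Conditions: PhNEt2, 130 °C
Reagents that add atoms: none
Why: Aromatic Claisen rearrangement of the aryl 1,1-dimethylallyl ether, in which C1' is substituted so the group can end only on C3', arriving as the 3-methylbut-2-enyl group and freeing the 2'-OH, while the amine solvent suppresses acid-catalysed cyclisation of the ortho-prenylphenol.

**Step 11**
Reactants: 16 MOM ether from step 10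
Product: 17 6-[(3R)-7-hydroxychroman-3-yl]-2,2-dimethyl-8-(3-methylbut-2-en-1-yl)-2H-chromen-7-ol (target)
Conditions: 1 M HCl in MeOH, rt to 40 °C
Reagents that add atoms: none
Why: Acid-catalysed methanolysis of the aryl MOM acetal, which should be much faster than protonation of the trisubstituted alkene or of the chromene under these mild conditions.

**Compound list**

1 | 4-bromobenzene-1,3-diol | Oc1ccc(Br)c(O)c1 | starting material
2 | ethyl 2-bromo-2-methylpropanoate | CCOC(=O)C(C)(C)Br | starting material
3 | ethyl 2-(4-bromo-3-hydroxyphenoxy)-2-methylpropanoate | CCOC(=O)C(C)(C)Oc1ccc(Br)c(O)c1 | intermediate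
4 | ethyl 2-[3-(benzyloxy)-4-bromophenoxy]-2-methylpropanoate | CCOC(=O)C(C)(C)Oc1ccc(Br)c(OCc2ccccc2)c1 | intermediate
5 | 7-hydroxychroman-4-one | O=C1CCOc2cc(O)ccc12 | starting material
6 | 7-(methoxymethoxy)chroman-4-one | COCOc1ccc2C(=O)CCOc2c1 | intermediate
7 | ethyl 2-{3-(benzyloxy)-4-[7-(methoxymethoxy)-4-oxochroman-3-yl]phenoxy}-2-methylpropanoate (racemic) | CCOC(=O)C(C)(C)Oc1ccc(C2COc3cc(OCOC)ccc3C2=O)c(OCc2ccccc2)c1 | intermediate
8 | ethyl 2-{3-(benzyloxy)-4-[(3R,4R)-4-hydroxy-7-(methoxymethoxy)chroman-3-yl]phenoxy}-2-methylpropanoate | CCOC(=O)C(C)(C)Oc1ccc([C@@H]2COc3cc(OCOC)ccc3[C@@H]2O)c(OCc2ccccc2)c1 | intermediate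
9 | ethyl 2-{3-hydroxy-4-[(3R)-7-(methoxymethoxy)chroman-3-yl]phenoxy}-2-methylpropanoate | CCOC(=O)C(C)(C)Oc1ccc([C@@H]2COc3cc(OCOC)ccc3C2)c(O)c1 | intermediate
10 | tert-butyl 2-methylbut-3-en-2-yl carbonate | C=CC(C)(C)OC(=O)OC(C)(C)C | starting material
11 | ethyl 2-{4-[(3R)-7-(methoxymethoxy)chroman-3-yl]-3-[(2-methylbut-3-en-2-yl)oxy]phenoxy}-2-methylpropanoate | CCOC(=O)C(C)(C)Oc1ccc([C@@H]2COc3cc(OCOC)ccc3C2)c(OC(C)(C)C=C)c1 | intermediate
12 | 2-{4-[(3R)-7-(methoxymethoxy)chroman-3-yl]-3-[(2-methylbut-3-en-2-yl)oxy]phenoxy}-2-methylpropanoic acid | OC(=O)C(C)(C)Oc1ccc([C@@H]2COc3cc(OCOC)ccc3C2)c(OC(C)(C)C=C)c1 | intermediate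
13 | acetylene | C#C | starting material
14 | 1,3-dioxoisoindolin-2-yl ester of acid 12 | O=C(ON1C(=O)c2ccccc2C1=O)C(C)(C)Oc1ccc([C@@H]2COc3cc(OCOC)ccc3C2)c(OC(C)(C)C=C)c1 | intermediate (not isolated)
15 | (3R)-3-{2,2-dimethyl-7-[(2-methylbut-3-en-2-yl)oxy]-2H-chromen-6-yl}-7-(methoxymethoxy)chroman | C=CC(C)(C)Oc1cc2OC(C)(C)C=Cc2cc1[C@@H]1COc2cc(OCOC)ccc2C1 | intermediate
16 | 6-[(3R)-7-(methoxymethoxy)chroman-3-yl]-2,2-dimethyl-8-(3-methylbut-2-en-1-yl)-2H-chromen-7-ol | CC(C)=CCc1c(O)c([C@@H]2COc3cc(OCOC)ccc3C2)cc2c1OC(C)(C)C=C2 | intermediate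
17 | 6-[(3R)-7-hydroxychroman-3-yl]-2,2-dimethyl-8-(3-methylbut-2-en-1-yl)-2H-chromen-7-ol | CC(C)=CCc1c(O)c([C@@H]2COc3cc(O)ccc3C2)cc2c1OC(C)(C)C=C2 | target

**Step count**

Total: 11 steps. Longest linear sequence: 10 steps (steps 1, 2 and 4 to 11, from 1).

**Steps most likely to fail**

Step 9 (proposed new method). The tertiary radical may add too slowly to acetylene, so that its oxidation to the oxocarbenium ion or hydrogen abstraction by the vinyl radical takes over; ring closure may also be split between C5' and C3'. Fallback with known chemistry, from 12 back to 15: 12 would be converted into 14 as above and irradiated with fac-Ir(ppy)3 and phenyl vinyl sulfone (3 equiv) in place of acetylene. Fast Giese addition of the tertiary radical, cyclisation of the electrophilic α-sulfonyl radical onto C5' and rearomatisation (the known radical (4+2) annulation with electron-poor alkenes) should give the 4''-(phenylsulfonyl)chroman F1 as a mixture of C4'' epimers. KOt-Bu in THF (0 °C to rt) would then eliminate benzenesulfinate to give 15.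

Step 4. The chromanone enolate may open by β-elimination of the aryloxide, the electron-rich ortho-benzyloxy aryl bromide may couple sluggishly, and the aryl palladium species may attack the benzyl ether by intramolecular C–H arylation. Fallback, from 4 back to 7, joining the rings at the chromone oxidation level: Miyaura borylation of 4 (B2pin2, Pd(dppf)Cl2, KOAc, dioxane, 90 °C) would give the pinacol boronate F2. Separately, purchased 2,4-dihydroxyacetophenone would be protected at the 4-OH (MOMCl, K2CO3, acetone) to 1-[2-hydroxy-4-(methoxymethoxy)phenyl]ethanone F3, condensed with DMF dimethyl acetal to the enaminone F4 and cyclised with iodine to 3-iodo-7-(methoxymethoxy)chromen-4-one F5. Suzuki coupling of F2 with F5 (Pd(PPh3)4, aqueous Na2CO3, DME, 80 °C) would give the isoflavone F6, and 1,4-reduction with LiBH(s-Bu)3 in THF at −78 °C would return to isoflavanone 7.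

Step 6. Cleavage of the C4–O bond may be incomplete, or dehydration to the isoflav-3-ene followed by hydrogenation may erode the configuration at C3. Fallback, from 8 back to 9, separating the two events: 8 would be acylated with 1,1'-thiocarbonyldiimidazole (DMAP, CH2Cl2) to the imidazole-1-carbothioate F7 and reduced with Bu3SnH/AIBN in toluene at 80 °C (Barton–McCombie deoxygenation) to the 4-deoxy benzyl ether F8. In the cis alcohol the C3–H is trans to the C4–O bond, so thermal syn elimination is not available. F8 would then be debenzylated with H2 and Pd/C in neutral EtOAc to give 9.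

**Further compounds**

F1 | step 9 | (3R)-3-{2,2-dimethyl-7-[(2-methylbut-3-en-2-yl)oxy]-4-(phenylsulfonyl)chroman-6-yl}-7-(methoxymethoxy)chroman (C4'' epimers) | C=CC(C)(C)Oc1cc2OC(C)(C)CC(S(=O)(=O)c3ccccc3)c2cc1[C@@H]1COc2cc(OCOC)ccc2C1
F2 | step 4 | ethyl 2-[3-(benzyloxy)-4-(4,4,5,5-tetramethyl-1,3,2-dioxaborolan-2-yl)phenoxy]-2-methylpropanoate | CCOC(=O)C(C)(C)Oc1ccc(B2OC(C)(C)C(C)(C)O2)c(OCc2ccccc2)c1
F3 | step 4 | 1-[2-hydroxy-4-(methoxymethoxy)phenyl]ethanone | CC(=O)c1ccc(OCOC)cc1O
F4 | step 4 | (E)-3-(dimethylamino)-1-[2-hydroxy-4-(methoxymethoxy)phenyl]prop-2-en-1-one | CN(C)/C=C/C(=O)c1ccc(OCOC)cc1O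
F5 | step 4 | 3-iodo-7-(methoxymethoxy)-4H-chromen-4-one | O=c1c(I)coc2cc(OCOC)ccc12
F6 | step 4 | ethyl 2-{3-(benzyloxy)-4-[7-(methoxymethoxy)-4-oxo-4H-chromen-3-yl]phenoxy}-2-methylpropanoate | CCOC(=O)C(C)(C)Oc1ccc(-c2coc3cc(OCOC)ccc3c2=O)c(OCc2ccccc2)c1
F7 | step 6 | O-[(3R,4R)-3-{2-(benzyloxy)-4-[(1-ethoxy-2-methyl-1-oxopropan-2-yl)oxy]phenyl}-7-(methoxymethoxy)chroman-4-yl] 1H-imidazole-1-carbothioate | CCOC(=O)C(C)(C)Oc1ccc([C@@H]2COc3cc(OCOC)ccc3[C@@H]2OC(=S)n2ccnc2)c(OCc2ccccc2)c1
F8 | step 6 | ethyl 2-{3-(benzyloxy)-4-[(3R)-7-(methoxymethoxy)chroman-3-yl]phenoxy}-2-methylpropanoate | CCOC(=O)C(C)(C)Oc1ccc([C@@H]2COc3cc(OCOC)ccc3C2)c(OCc2ccccc2)c1
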